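**Plan**
- Retrosynthesis: the two isovalerate C–O bonds are cut first (diol), then the C(sp)–CH2 bond of the butynyl arm (terminal alkyne plus a diazoacetate two-carbon unit), then the alkyne terminus (one-carbon homologation of an aldehyde).
- Ring A, the alkyne-bearing thiophene, is cut at S1–C2 and C4–C5. Its C3 and C4 carry only hydrogen, C2 carries ring B and C5 carries a single carbon, so C2–C3–C4 map onto a beta-chloroacrolein and S1–C5 with its one-carbon handle onto mercaptoacetaldehyde.
- Forward: ring B is bought as methyl 5-acetylthiophene-2-carboxylate. The acetyl group is chloroformylated, ring A is closed, the chain is extended by one and then two carbons, both esters are reduced together and both alcohols are acylated together.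
- Stereochemistry: the target has no stereocentre and no stereogenic double bond. The Z geometry of the chloroenal and the transient stereocentres of the aldol adduct disappear on aromatisation.

Key step: step 2

Remark: ring A is the thiophene carrying the alkyne (S1, C2 bonded to ring B, C3, C4, C5 bonded to the alkyne); ring B carries the acyloxymethyl group. Iminium salt 2 is written as its chloride, although dichlorophosphate may be the counter-ion in the flask.

**Step 1**
Reactants: 1 methyl 5-acetylthiophene-2-carboxylate
Product: 3 methyl 5-[(Z)-1-chloro-3-oxoprop-1-enyl]thiophene-2-carboxylate, via chlorovinyl iminium chloride 2 (not isolated)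
Conditions: POCl3 (3 equiv), DMF, 0 °C to 60 °C; then aq. NaOAc, 0 °C
Reagents that add atoms: N,N-dimethylformamide CN(C)C=O (formyl carbon); phosphoryl chloride O=P(Cl)(Cl)Cl (chlorine); water O (aldehyde oxygen)
Why: Vilsmeier–Haack–Arnold chloroformylation: the enol of the aryl methyl ketone is formylated by the chloromethyleneiminium reagent, the vinylogous amide is converted into iminium salt 2, and hydrolysis should give the Z enal (aryl trans to CHO, the more stable isomer), while the doubly deactivated thiophene ring is not formylated.

**Step 2**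
Reactants: 3 methyl 5-[(Z)-1-chloro-3-oxoprop-1-enyl]thiophene-2-carboxylate; 4 1,4-dithiane-2,5-diol
Product: 8 methyl 5'-formyl-2,2'-bithiophene-5-carboxylate, via mercaptoacetaldehyde 5 (not isolated), via vinyl sulfide dialdehyde 6 (not isolated), via aldol adduct 7 (not isolated)
Conditions: 4 (0.6 equiv), Et3N (2.2 equiv), DMF, N2, 0 °C to rt, then 60 °C
Reagents that add atoms: none
Why: Fiesselmann-type thiophene synthesis: Et3N cracks dimer 4 to mercaptoacetaldehyde 5, whose thiolate adds to the chlorine-bearing carbon of the vinylogous acid chloride 3 and expels chloride with retention of the Z geometry, forming the S1–C2 bond of ring A in vinyl sulfide 6. The S–CH2–CHO unit of 6 is the only enolisable site; its enolate attacks the enal carbonyl held cis to sulfur and forms C4–C5 in a 5-exo-trig intramolecular aldol addition that closes ring A as hydroxy-dihydrothiophene 7. E1cB loss of water from 7 aromatises the ring and erases its two transient stereocentres, so no stereochemistry has to be controlled. The closest known reactions are the condensation of beta-chlorovinyl aldehydes with thioglycolates or mercaptoacetone and the conversion of 2-halo(hetero)aryl aldehydes into 2-formyl benzo-fused thiophenes with the same dithianediol. Only regiocontrol is needed: sulfur can enter only where chloride leaves, chloride loss from the first adduct should outrun any aldol through the enal alpha-carbon, and afterwards that push–pull carbon is a poor nucleophile whereas the alpha-thio aldehyde is readily enolised by the amine. The non-enolisable methyl ester on ring B is inert to Et3N and leaves the two ends of the bithiophene at different oxidation levels.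

**Step 3**
Reactants: 8 methyl 5'-formyl-2,2'-bithiophene-5-carboxylate
Product: 9 methyl 5'-ethynyl-2,2'-bithiophene-5-carboxylate
Conditions: dimethyl (1-diazo-2-oxopropyl)phosphonate (1.3 equiv), K2CO3 (2 equiv), MeOH/THF, 0 °C to rt
Reagents that add atoms: dimethyl (1-diazo-2-oxopropyl)phosphonate CC(=O)C(=[N+]=[N-])P(=O)(OC)OC (terminal alkyne carbon)
Why: Seyferth–Gilbert homologation in the Ohira–Bestmann form: the diazomethylphosphonate anion released by methanolysis adds to the non-enolisable heteroaryl aldehyde, and Horner–Wadsworth–Emmons-type elimination, loss of N2 and 1,2-hydride shift should give the terminal alkyne, while the methyl ester only undergoes degenerate exchange in K2CO3/MeOH.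

**Step 4**
Reactants: 9 methyl 5'-ethynyl-2,2'-bithiophene-5-carboxylate; 10 ethyl diazoacetate
Product: 11 methyl 5'-(4-ethoxy-4-oxobut-1-yn-1-yl)-2,2'-bithiophene-5-carboxylate
Conditions: 10 (1.2 equiv), CuI (5 mol %), MeCN, N2, rt
Reagents that add atoms: none
Why: Copper-catalysed coupling of a terminal alkyne with a diazo ester: the copper acetylide traps the carbene from 10, and migratory insertion and protonation form the C(sp)–CH2 bond under neutral conditions, so the 3-alkynoate should not drift to the allenoate and the ester and both thiophenes are tolerated.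

**Step 5**
Reactants: 11 methyl 5'-(4-ethoxy-4-oxobut-1-yn-1-yl)-2,2'-bithiophene-5-carboxylate
Product: 12 4-[5'-(hydroxymethyl)-2,2'-bithiophen-5-yl]but-3-yn-1-ol
Conditions: i-Bu2AlH (5 equiv), CH2Cl2, −78 °C to −20 °C; then aq. KNaC4H4O6 (Rochelle salt)
Reagents that add atoms: none
Why: Exhaustive ester reduction with an electrophilic aluminium hydride: at low temperature i-Bu2AlH should reduce both the thiophene methyl ester and the 3-alkynoate to primary alcohols without deprotonating the propargylic CH2 or hydroaluminating the internal aryl alkyne, and the neutral tartrate work-up spares the acid-sensitive thienylmethanol.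

**Step 6**
Reactants: 12 4-[5'-(hydroxymethyl)-2,2'-bithiophen-5-yl]but-3-yn-1-ol; 13 3-methylbutanoyl chloride (isovaleryl chloride)
Product: 14 4-[5'-({[3-methylbutanoyl]oxy}methyl)-2,2'-bithiophen-5-yl]but-3-yn-1-yl 3-methylbutanoate (CNP0154475.0)
Conditions: 13 (2.5 equiv), Et3N (3 equiv), DMAP (0.1 equiv), CH2Cl2, 0 °C to rt
Reagents that add atoms: none
Why: DMAP-catalysed acylation with an acyl chloride: both primary alcohols should be esterified in one operation, and the amine base removes HCl so that the thienylmethyl C–O bond does not ionise.

**Compound list**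
1 | methyl 5-acetylthiophene-2-carboxylate | COC(=O)c1ccc(C(C)=O)s1 | starting material
2 | N-{(2Z)-3-chloro-3-[5-(methoxycarbonyl)thiophen-2-yl]prop-2-en-1-ylidene}-N-methylmethanaminium chloride (chlorovinyl iminium chloride; not isolated) | COC(=O)c1ccc(/C(Cl)=C/C=[N+](C)C)s1.[Cl-] | intermediate
3 | methyl 5-[(Z)-1-chloro-3-oxoprop-1-enyl]thiophene-2-carboxylate | COC(=O)c1ccc(/C(Cl)=C/C=O)s1 | intermediate
4 | 1,4-dithiane-2,5-diol | OC1CSC(O)CS1 | starting material
5 | 2-sulfanylacetaldehyde (mercaptoacetaldehyde; not isolated) | O=CCS | intermediate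
6 | methyl 5-{(1Z)-3-oxo-1-[(2-oxoethyl)sulfanyl]prop-1-en-1-yl}thiophene-2-carboxylate (vinyl sulfide dialdehyde; not isolated) | COC(=O)c1ccc(/C(SCC=O)=C/C=O)s1 | intermediate
7 | methyl 5-(5-formyl-4-hydroxy-4,5-dihydrothiophen-2-yl)thiophene-2-carboxylate (aldol adduct, racemic diastereomer mixture; not isolated) | COC(=O)c1ccc(C2=CC(O)C(C=O)S2)s1 | intermediate
8 | methyl 5'-formyl-2,2'-bithiophene-5-carboxylate | COC(=O)c1ccc(-c2ccc(C=O)s2)s1 | intermediate
9 | methyl 5'-ethynyl-2,2'-bithiophene-5-carboxylate | COC(=O)c1ccc(-c2ccc(C#C)s2)s1 | intermediate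
10 | ethyl diazoacetate | CCOC(=O)C=[N+]=[N-] | starting material
11 | methyl 5'-(4-ethoxy-4-oxobut-1-yn-1-yl)-2,2'-bithiophene-5-carboxylate | CCOC(=O)CC#Cc1ccc(-c2ccc(C(=O)OC)s2)s1 | intermediate
12 | 4-[5'-(hydroxymethyl)-2,2'-bithiophen-5-yl]but-3-yn-1-ol | OCCC#Cc1ccc(-c2ccc(CO)s2)s1 | intermediate
13 | 3-methylbutanoyl chloride (isovaleryl chloride) | CC(C)CC(=O)Cl | starting material
14 | 4-[5'-({[3-methylbutanoyl]oxy}methyl)-2,2'-bithiophen-5-yl]but-3-yn-1-yl 3-methylbutanoate | CC(C)CC(=O)OCCC#Cc1ccc(-c2ccc(COC(=O)CC(C)C)s2)s1 | target

**Totals**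
Total step count: 6. Longest linear sequence: 6 steps (1 → 3 → 8 → 9 → 11 → 12 → 14).

**Steps most likely to fail**

Step 2. The aldol may close in the reverse sense, with the enal alpha-carbon attacking the carbonyl of the mercaptoacetaldehyde unit, or free mercaptoacetaldehyde may self-condense before it is captured. Ring A would then form with the formyl group misplaced or not at all. The fallback sets out from 3 and changes the donor to an alpha-mercapto ester whose carbonyl cannot act as the aldol acceptor. tert-Butyl 2-sulfanylacetate with K2CO3 in DMF (rt to 60 °C) should form the same S1–C2 and C4–C5 bonds and give 5'-tert-butyl 5-methyl 2,2'-bithiophene-5,5'-dicarboxylate F1. CF3CO2H in CH2Cl2 should cleave only the tert-butyl ester to 5'-(methoxycarbonyl)-2,2'-bithiophene-5-carboxylic acid F2. BH3·SMe2 in THF should reduce the acid beside the methyl ester to methyl 5'-(hydroxymethyl)-2,2'-bithiophene-5-carboxylate F3. MnO2 in CH2Cl2 should oxidise the thienylic alcohol, and the route is rejoined at 8.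

Step 4. Oxidative dimerisation of the alkyne, dimerisation of the carbene, or prototropic drift of the 3-alkynoate to the allenoate during reaction or chromatography may erode the two-carbon extension. The fallback sets out from 9 and replaces steps 4 and 5 by epoxide chemistry. i-Bu2AlH in CH2Cl2 at −78 °C should give (5'-ethynyl-2,2'-bithiophen-5-yl)methanol F4. TBSCl and imidazole in DMF should give tert-butyl[(5'-ethynyl-2,2'-bithiophen-5-yl)methoxy]dimethylsilane F5. Deprotonation with n-BuLi in THF at −78 °C and opening of ethylene oxide assisted by BF3·OEt2 should give 4-[5'-({[tert-butyl(dimethyl)silyl]oxy}methyl)-2,2'-bithiophen-5-yl]but-3-yn-1-ol F6. Bu4NF in THF removes the silyl group, and the route is rejoined at 12.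

Step 1. Chloroformylation of the electron-poor ketone may stay incomplete, and the vinylic chloride may be lost by hydrolysis or the Z geometry eroded in the hot acidic mixture and on aqueous work-up. The fallback sets out from 1 and separates C–C bond formation from chlorination. Me2NCH(OMe)2 in toluene at 100 °C should give methyl 5-[(2E)-3-(dimethylamino)prop-2-enoyl]thiophene-2-carboxylate F7. Oxalyl chloride in CH2Cl2 at 0 °C should convert this enaminone into iminium chloride 2, and buffered hydrolysis returns to the route at 3.

**Further compounds**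
F1 | step 2 | 5'-tert-butyl 5-methyl 2,2'-bithiophene-5,5'-dicarboxylate | COC(=O)c1ccc(-c2ccc(C(=O)OC(C)(C)C)s2)s1
F2 | step 2 | 5'-(methoxycarbonyl)-2,2'-bithiophene-5-carboxylic acid | COC(=O)c1ccc(-c2ccc(C(=O)O)s2)s1
F3 | step 2 | methyl 5'-(hydroxymethyl)-2,2'-bithiophene-5-carboxylate | COC(=O)c1ccc(-c2ccc(CO)s2)s1
F4 | step 4 | (5'-ethynyl-2,2'-bithiophen-5-yl)methanol | OCc1ccc(-c2ccc(C#C)s2)s1
F5 | step 4 | tert-butyl[(5'-ethynyl-2,2'-bithiophen-5-yl)methoxy]dimethylsilane | CC(C)(C)[Si](C)(C)OCc1ccc(-c2ccc(C#C)s2)s1
F6 | step 4 | 4-[5'-({[tert-butyl(dimethyl)silyl]oxy}methyl)-2,2'-bithiophen-5-yl]but-3-yn-1-ol | CC(C)(C)[Si](C)(C)OCc1ccc(-c2ccc(C#CCCO)s2)s1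
F7 | step 1 | methyl 5-[(2E)-3-(dimethylamino)prop-2-enoyl]thiophene-2-carboxylate | COC(=O)c1ccc(C(=O)/C=C/N(C)C)s1
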